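**Plan**
- Retrosynthesis (drimane numbering): cut the cinnamate ester at O–C1; cut C9–C11 and C8–C12 back to a C9 ketone; cut ring A at C1–C2 and C3–C4 into a two-carbon acrylate unit and a ring-B aldehyde; cut C5–C4 and C10–C1 back to 2-methylcyclohexane-1,3-dione, an isopropenyl nucleophile and formaldehyde.
- Forward: ring B comes from the dione; ring A is closed onto it in one operation; the C1 oxidation level is then adjusted, the ester is attached, and the ene-dialdehyde is built last on ring B.
- Enabling feature: in the ring-B precursor the formyl carbon C1 (on quaternary C10) and the isopropenyl carbon C4 (on carbinol C5) sit trans on adjacent ring carbons, i.e. a γ,δ-unsaturated aldehyde. A tertiary radical at C4 and the electrophilic C1 can therefore be bridged by the two carbons of an acrylate to give a trans-fused six-membered ring A.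
- Stereochemistry: C10 from CBS desymmetrisation of the prochiral dione (the C9 carbinol is a temporary control centre); C5 from axial organocerium addition; C1 from hydroxyl-directed reduction; C9 from α-face hydroboration; the E alkene from p-coumaric acid.

Key step: step 7

Remark: the (S)-CBS catalyst is assumed to give the (R)-carbinol at C9 by the usual model (quaternary side as the large group); if the sense were opposite, the (R)-catalyst would be used.

Step 1
Reactants: 1 2-methylcyclohexane-1,3-dione; 2 formaldehyde (37% in water)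
Product: 3 2-(hydroxymethyl)-2-methylcyclohexane-1,3-dione
Conditions: 37% aq. CH2O, Et3N (5 mol %), THF/H2O, 0 °C to rt
Reagents that add atoms: none
Why: Aldol hydroxymethylation of the acidic C2–H of the 1,3-dione gives the quaternary carbon (future C10 bearing C1); the product is still prochiral.

Step 2
Reactants: 3 2-(hydroxymethyl)-2-methylcyclohexane-1,3-dione
Product: 4 2-methyl-2-[(triethylsilyloxy)methyl]cyclohexane-1,3-dione
Conditions: TESCl, imidazole, CH2Cl2, 0 °C
Reagents that add atoms: chlorotriethylsilane, CC[Si](Cl)(CC)CC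
Why: Silylation of the primary alcohol blocks retro-aldol loss of formaldehyde and installs a group that step 6 can oxidise directly.

Step 3
Reactants: 4 2-methyl-2-[(triethylsilyloxy)methyl]cyclohexane-1,3-dione
Product: 5 (2R,3R)-3-hydroxy-2-methyl-2-[(triethylsilyloxy)methyl]cyclohexan-1-one
Conditions: (S)-2-methyl-CBS-oxazaborolidine (0.2 equiv), BH3·SMe2 (0.6 equiv), THF, −30 °C; MeOH
Reagents that add atoms: none
Why: Corey–Bakshi–Shibata reduction desymmetrises the dione: the catalyst fixes the (R) carbinol (C9) and hydride enters the carbonyl whose open face is anti to the larger CH2OTES group, so the hydroxyl is cis to CH2OTES and C10 becomes a stereocentre of the required sense (the minor diastereomer should be separable).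

Step 4
Reactants: 5 (2R,3R)-3-hydroxy-2-methyl-2-[(triethylsilyloxy)methyl]cyclohexan-1-one
Product: 6 (2R,3R)-3-[(tert-butyldimethylsilyl)oxy]-2-methyl-2-[(triethylsilyloxy)methyl]cyclohexan-1-one
Conditions: TBSOTf, 2,6-lutidine, CH2Cl2, −78 °C
Reagents that add atoms: tert-butyldimethylsilyl trifluoromethanesulfonate, CC(C)(C)[Si](C)(C)OS(=O)(=O)C(F)(F)F
Why: Silylation of the secondary alcohol gives a bulky ether that should stay equatorial in step 5 and survive until step 13.

Step 5
Reactants: 6 (2R,3R)-3-[(tert-butyldimethylsilyl)oxy]-2-methyl-2-[(triethylsilyloxy)methyl]cyclohexan-1-one; 7 isopropenylmagnesium bromide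
Product: 8 (1R,2R,3R)-3-[(tert-butyldimethylsilyl)oxy]-2-methyl-1-(prop-1-en-2-yl)-2-[(triethylsilyloxy)methyl]cyclohexan-1-ol
Conditions: CeCl3 (anhydrous), THF, −78 °C
Reagents that add atoms: none
Why: Organocerium 1,2-addition to a hindered, enolisable ketone: in the chair with the C9 silyloxy group equatorial the CH2OTES group on C10 is axial, so the nucleophile should attack axially from the opposite face, setting C5 with the hydroxyl cis to C1 and the isopropenyl group cis to the C10 methyl.

Step 6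
Reactants: 8 (1R,2R,3R)-3-[(tert-butyldimethylsilyl)oxy]-2-methyl-1-(prop-1-en-2-yl)-2-[(triethylsilyloxy)methyl]cyclohexan-1-ol
Product: 9 (1R,2R,6R)-6-[(tert-butyldimethylsilyl)oxy]-2-hydroxy-1-methyl-2-(prop-1-en-2-yl)cyclohexane-1-carbaldehyde
Conditions: (COCl)2 (4 equiv), DMSO (8 equiv), CH2Cl2, −78 to −30 °C; then Et3N, −78 °C to rt
Reagents that add atoms: none
Why: Swern oxidation converts a primary triethylsilyl ether directly into the aldehyde, while the secondary TBS ether and the tertiary alcohol should be untouched.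

Step 7
Reactants: 9 (1R,2R,6R)-6-[(tert-butyldimethylsilyl)oxy]-2-hydroxy-1-methyl-2-(prop-1-en-2-yl)cyclohexane-1-carbaldehyde; 10 benzyl acrylate
Product: 13 benzyl 9α-[(tert-butyldimethylsilyl)oxy]-1,5α-dihydroxy-11,12-dinordrimane-2-carboxylate (trans-fused; C1/C2 epimers carried together), via tertiary C4 radical 11 (not isolated), via ester enolate 12 (not isolated)
Conditions: Fe(acac)3 (0.3 equiv), PhSiH3 (2.5 equiv), benzyl acrylate (3 equiv), EtOH/ethylene glycol (5:1), 0 °C to rt, argon
Reagents that add atoms: none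
Why: An iron hydride formed from Fe(acac)3 and PhSiH3 transfers a hydrogen atom to the CH2 terminus of the isopropenyl group to give the tertiary C4 radical 11, which adds to benzyl acrylate (Giese addition, C3–C4 bond); the α-ester radical is reduced by divalent iron to enolate 12 (radical–polar crossover), which adds to the C1 aldehyde (C1–C2 bond). The closest known reaction type is the hydrogen-atom-transfer-initiated radical–polar crossover annulation of γ,δ-unsaturated carbonyl compounds with conjugate acceptors, and 9 is such a γ,δ-unsaturated aldehyde. Ring A closes by a 6-(enolexo)-exo-trig aldol addition through a chair transition state, and because the C4 and C1 arms were placed trans on ring B in steps 3 and 5 the ring fusion can only be trans. The new centres C1 and C2 should form mainly with equatorial hydroxyl and ester groups from that chair, but neither is relied on: C2 loses its substituent in step 9 and C1 is reset in steps 8 and 10. The step needs hydrogen-atom transfer at the 1,1-disubstituted alkene only, capture of 11 by the acrylate faster than its reduction, and aldol closure faster than protonation of 12; the substrate secures these by carrying no other alkene, by giving a nucleophilic tertiary radical matched to the electron-poor acrylate used in excess, and by holding a non-enolisable aldehyde in position for six-membered ring closure.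

Step 8
Reactants: 13 benzyl 9α-[(tert-butyldimethylsilyl)oxy]-1,5α-dihydroxy-11,12-dinordrimane-2-carboxylate
Product: 14 benzyl 9α-[(tert-butyldimethylsilyl)oxy]-5α-hydroxy-1-oxo-11,12-dinordrimane-2-carboxylate
Conditions: Dess–Martin periodinane, NaHCO3, CH2Cl2, rt
Reagents that add atoms: none
Why: Dess–Martin oxidation of the secondary C1 carbinol gives the β-keto ester and merges the C1/C2 epimers; the tertiary alcohol cannot be oxidised.

Step 9
Reactants: 14 benzyl 9α-[(tert-butyldimethylsilyl)oxy]-5α-hydroxy-1-oxo-11,12-dinordrimane-2-carboxylate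
Product: 16 9α-[(tert-butyldimethylsilyl)oxy]-5α-hydroxy-11,12-dinordriman-1-one, via β-keto acid 15 (not isolated)
Conditions: H2 (1 atm), Pd/C (10%), EtOAc, rt; then 50 °C
Reagents that add atoms: none
Why: Hydrogenolysis of the benzyl ester gives the β-keto acid, which should lose CO2 on gentle warming; no alkene is present and the silyl ether is inert.

Step 10
Reactants: 16 9α-[(tert-butyldimethylsilyl)oxy]-5α-hydroxy-11,12-dinordriman-1-one
Product: 17 9α-[(tert-butyldimethylsilyl)oxy]-11,12-dinordrimane-1β,5α-diol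
Conditions: Me4NBH(OAc)3, MeCN/AcOH (1:1), −25 °C
Reagents that add atoms: none
Why: Evans–Saksena reduction: the axial 5α-hydroxyl exchanges onto boron and delivers hydride intramolecularly to the α face of the C1 ketone, which should give the anti-1,3-diol, i.e. the equatorial 1β-alcohol.

Step 11
Reactants: 18 (E)-p-coumaric acid
Product: 20 (E)-3-[4-(triisopropylsilyloxy)phenyl]prop-2-enoic acid, via bis-silylated ester 19 (not isolated)
Conditions: TIPSCl (2.2 equiv), imidazole, DMF, rt; then K2CO3, THF/MeOH/H2O, 0 °C; citric acid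
Reagents that add atoms: chlorotriisopropylsilane, CC(C)[Si](Cl)(C(C)C)C(C)C
Why: Bis-silylation followed by selective hydrolysis of the labile silyl ester leaves the phenol as a TIPS ether; the E double bond is that of the starting acid.

Step 12
Reactants: 17 9α-[(tert-butyldimethylsilyl)oxy]-11,12-dinordrimane-1β,5α-diol; 20 (E)-3-[4-(triisopropylsilyloxy)phenyl]prop-2-enoic acid
Product: 21 9α-[(tert-butyldimethylsilyl)oxy]-5α-hydroxy-11,12-dinordriman-1β-yl (E)-3-[4-(triisopropylsilyloxy)phenyl]prop-2-enoate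
Conditions: EDC·HCl, DMAP, CH2Cl2, rt
Reagents that add atoms: none
Why: Steglich esterification acylates the equatorial secondary 1β-hydroxyl; the tertiary 5α-hydroxyl should not react.

Step 13
Reactants: 21 9α-[(tert-butyldimethylsilyl)oxy]-5α-hydroxy-11,12-dinordriman-1β-yl (E)-3-[4-(triisopropylsilyloxy)phenyl]prop-2-enoate
Product: 22 5α,9α-dihydroxy-11,12-dinordriman-1β-yl (E)-3-[4-(triisopropylsilyloxy)phenyl]prop-2-enoate
Conditions: HF·pyridine, pyridine, THF, 0 °C to rt
Reagents that add atoms: none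
Why: Acidic fluoride should cleave the alkyl TBS ether faster than the aryl TIPS ether, which is less basic at oxygen and more hindered at silicon.

Step 14
Reactants: 22 5α,9α-dihydroxy-11,12-dinordriman-1β-yl (E)-3-[4-(triisopropylsilyloxy)phenyl]prop-2-enoate
Product: 24 5α-hydroxy-9-oxo-11,12-dinordrim-7-en-1β-yl (E)-3-[4-(triisopropylsilyloxy)phenyl]prop-2-enoate, via C9 ketone 23 (not isolated)
Conditions: IBX (4 equiv), DMSO/fluorobenzene (1:2), 70 °C
Reagents that add atoms: none
Why: IBX oxidises the C9 alcohol to the ketone and then dehydrogenates it in the same pot; desaturation can only go toward C8–C7 because C10 is quaternary.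

Step 15
Reactants: 24 5α-hydroxy-9-oxo-11,12-dinordrim-7-en-1β-yl (E)-3-[4-(triisopropylsilyloxy)phenyl]prop-2-enoate; 2 formaldehyde (37% in water)
Product: 25 5α,12-dihydroxy-9-oxo-11-nordrim-7-en-1β-yl (E)-3-[4-(triisopropylsilyloxy)phenyl]prop-2-enoate
Conditions: DMAP (0.2 equiv), THF/H2O (1:1), rt
Reagents that add atoms: none
Why: Morita–Baylis–Hillman reaction of the β-unsubstituted enone with formaldehyde installs C12 as a hydroxymethyl group on C8 and keeps the C7–C8 double bond.

Step 16
Reactants: 25 5α,12-dihydroxy-9-oxo-11-nordrim-7-en-1β-yl (E)-3-[4-(triisopropylsilyloxy)phenyl]prop-2-enoate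
Product: 26 5α,12-dihydroxydrima-7,9(11)-dien-1β-yl (E)-3-[4-(triisopropylsilyloxy)phenyl]prop-2-enoate
Conditions: Zn, CH2Br2, TiCl4 (pre-formed reagent), THF/CH2Cl2, 0 °C to rt
Reagents that add atoms: dibromomethane, BrCBr
Why: Takai–Lombardo methylenation converts hindered, enolisable ketones into methylene compounds without attacking esters, and introduces C11.

Step 17
Reactants: 26 5α,12-dihydroxydrima-7,9(11)-dien-1β-yl (E)-3-[4-(triisopropylsilyloxy)phenyl]prop-2-enoate
Product: 28 5α,11,12-trihydroxydrim-7-en-1β-yl (E)-3-[4-(triisopropylsilyloxy)phenyl]prop-2-enoate, via C11 alkylborane 27 (not isolated)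
Conditions: 9-BBN (4 equiv), THF, 0 °C to rt; then NaBO3·4H2O, THF/H2O, rt
Reagents that add atoms: sodium perborate, [Na+].[O-]OB=O
Why: Hydroboration of the exocyclic double bond of the diene should place boron on C11 and hydrogen on C9 from the α face, anti to the axial C10 methyl (the established sense for drima-7,9(11)-dienes), and oxidation gives the 11,12-diol with 9α-H.

Step 18
Reactants: 28 5α,11,12-trihydroxydrim-7-en-1β-yl (E)-3-[4-(triisopropylsilyloxy)phenyl]prop-2-enoate
Product: 29 5α-hydroxy-11,12-dioxodrim-7-en-1β-yl (E)-3-[4-(triisopropylsilyloxy)phenyl]prop-2-enoate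
Conditions: (COCl)2, DMSO, CH2Cl2, −78 °C; then i-Pr2NEt, −78 to −40 °C
Reagents that add atoms: none
Why: Swern oxidation of both primary alcohols at low temperature with a hindered amine should give the ene-dialdehyde without epimerising C9; the tertiary alcohol is inert.

Step 19
Reactants: 29 5α-hydroxy-11,12-dioxodrim-7-en-1β-yl (E)-3-[4-(triisopropylsilyloxy)phenyl]prop-2-enoate
Product: 30 CNP0323926.1, 5α-hydroxy-11,12-dioxodrim-7-en-1β-yl (E)-3-(4-hydroxyphenyl)prop-2-enoate
Conditions: TBAF/AcOH (1:1), THF, 0 °C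
Reagents that add atoms: none
Why: Buffered fluoride removes the aryl silyl ether quickly while the acetic acid keeps the medium non-basic, so the base-sensitive C9 centre should not epimerise.

**Compound list**
1 | 2-methylcyclohexane-1,3-dione | CC1C(=O)CCCC1=O | starting material
2 | formaldehyde (37% in water) | C=O | starting material
3 | 2-(hydroxymethyl)-2-methylcyclohexane-1,3-dione | CC1(CO)C(=O)CCCC1=O | intermediate
4 | 2-methyl-2-[(triethylsilyloxy)methyl]cyclohexane-1,3-dione | CC1(CO[Si](CC)(CC)CC)C(=O)CCCC1=O | intermediate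
5 | (2R,3R)-3-hydroxy-2-methyl-2-[(triethylsilyloxy)methyl]cyclohexan-1-one | C[C@]1(CO[Si](CC)(CC)CC)C(=O)CCC[C@H]1O | intermediate
6 | (2R,3R)-3-[(tert-butyldimethylsilyl)oxy]-2-methyl-2-[(triethylsilyloxy)methyl]cyclohexan-1-one | C[C@]1(CO[Si](CC)(CC)CC)C(=O)CCC[C@H]1O[Si](C)(C)C(C)(C)C | intermediate
7 | isopropenylmagnesium bromide | C=C(C)[Mg]Br | starting material
8 | (1R,2R,3R)-3-[(tert-butyldimethylsilyl)oxy]-2-methyl-1-(prop-1-en-2-yl)-2-[(triethylsilyloxy)methyl]cyclohexan-1-ol | C[C@]1(CO[Si](CC)(CC)CC)[C@](O)(C(C)=C)CCC[C@H]1O[Si](C)(C)C(C)(C)C | intermediate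
9 | (1R,2R,6R)-6-[(tert-butyldimethylsilyl)oxy]-2-hydroxy-1-methyl-2-(prop-1-en-2-yl)cyclohexane-1-carbaldehyde | C[C@]1(C=O)[C@](O)(C(C)=C)CCC[C@H]1O[Si](C)(C)C(C)(C)C | intermediate
10 | benzyl acrylate | C=CC(=O)OCc1ccccc1 | starting material
11 | tertiary C4 radical formed from 9 by hydrogen-atom transfer | C[C@]1(C=O)[C@](O)([C](C)C)CCC[C@H]1O[Si](C)(C)C(C)(C)C | intermediate
12 | benzyl ester enolate formed from 11 and 10 | C[C@]1(C=O)[C@](O)(C(C)(C)CC=C([O-])OCc2ccccc2)CCC[C@H]1O[Si](C)(C)C(C)(C)C | intermediate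
13 | benzyl 9α-[(tert-butyldimethylsilyl)oxy]-1,5α-dihydroxy-11,12-dinordrimane-2-carboxylate (C1/C2 epimers) | CC1(C)CC(C(=O)OCc2ccccc2)C(O)[C@]2(C)[C@H](O[Si](C)(C)C(C)(C)C)CCC[C@@]12O | intermediate
14 | benzyl 9α-[(tert-butyldimethylsilyl)oxy]-5α-hydroxy-1-oxo-11,12-dinordrimane-2-carboxylate | CC1(C)CC(C(=O)OCc2ccccc2)C(=O)[C@]2(C)[C@H](O[Si](C)(C)C(C)(C)C)CCC[C@@]12O | intermediate
15 | 9α-[(tert-butyldimethylsilyl)oxy]-5α-hydroxy-1-oxo-11,12-dinordrimane-2-carboxylic acid | CC1(C)CC(C(O)=O)C(=O)[C@]2(C)[C@H](O[Si](C)(C)C(C)(C)C)CCC[C@@]12O | intermediate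
16 | 9α-[(tert-butyldimethylsilyl)oxy]-5α-hydroxy-11,12-dinordriman-1-one | CC1(C)CCC(=O)[C@]2(C)[C@H](O[Si](C)(C)C(C)(C)C)CCC[C@@]12O | intermediate
17 | 9α-[(tert-butyldimethylsilyl)oxy]-11,12-dinordrimane-1β,5α-diol | CC1(C)CC[C@@H](O)[C@]2(C)[C@H](O[Si](C)(C)C(C)(C)C)CCC[C@@]12O | intermediate
18 | (E)-p-coumaric acid | OC(=O)/C=C/c1ccc(O)cc1 | starting material
19 | triisopropylsilyl (E)-3-[4-(triisopropylsilyloxy)phenyl]prop-2-enoate | CC(C)[Si](OC(=O)/C=C/c1ccc(O[Si](C(C)C)(C(C)C)C(C)C)cc1)(C(C)C)C(C)C | intermediate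
20 | (E)-3-[4-(triisopropylsilyloxy)phenyl]prop-2-enoic acid | OC(=O)/C=C/c1ccc(O[Si](C(C)C)(C(C)C)C(C)C)cc1 | intermediate
21 | 9α-[(tert-butyldimethylsilyl)oxy]-5α-hydroxy-11,12-dinordriman-1β-yl (E)-3-[4-(triisopropylsilyloxy)phenyl]prop-2-enoate | CC1(C)CC[C@@H](OC(=O)/C=C/c2ccc(O[Si](C(C)C)(C(C)C)C(C)C)cc2)[C@]2(C)[C@H](O[Si](C)(C)C(C)(C)C)CCC[C@@]12O | intermediate
22 | 5α,9α-dihydroxy-11,12-dinordriman-1β-yl (E)-3-[4-(triisopropylsilyloxy)phenyl]prop-2-enoate | CC1(C)CC[C@@H](OC(=O)/C=C/c2ccc(O[Si](C(C)C)(C(C)C)C(C)C)cc2)[C@]2(C)[C@H](O)CCC[C@@]12O | intermediate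
23 | 5α-hydroxy-9-oxo-11,12-dinordriman-1β-yl (E)-3-[4-(triisopropylsilyloxy)phenyl]prop-2-enoate | CC1(C)CC[C@@H](OC(=O)/C=C/c2ccc(O[Si](C(C)C)(C(C)C)C(C)C)cc2)[C@]2(C)C(=O)CCC[C@@]12O | intermediate
24 | 5α-hydroxy-9-oxo-11,12-dinordrim-7-en-1β-yl (E)-3-[4-(triisopropylsilyloxy)phenyl]prop-2-enoate | CC1(C)CC[C@@H](OC(=O)/C=C/c2ccc(O[Si](C(C)C)(C(C)C)C(C)C)cc2)[C@]2(C)C(=O)C=CC[C@@]12O | intermediate
25 | 5α,12-dihydroxy-9-oxo-11-nordrim-7-en-1β-yl (E)-3-[4-(triisopropylsilyloxy)phenyl]prop-2-enoate | CC1(C)CC[C@@H](OC(=O)/C=C/c2ccc(O[Si](C(C)C)(C(C)C)C(C)C)cc2)[C@]2(C)C(=O)C(CO)=CC[C@@]12O | intermediate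
26 | 5α,12-dihydroxydrima-7,9(11)-dien-1β-yl (E)-3-[4-(triisopropylsilyloxy)phenyl]prop-2-enoate | CC1(C)CC[C@@H](OC(=O)/C=C/c2ccc(O[Si](C(C)C)(C(C)C)C(C)C)cc2)[C@]2(C)C(=C)C(CO)=CC[C@@]12O | intermediate
27 | C11 9-borabicyclononyl borane (12-O-borinate) from 26 | CC1(C)CC[C@@H](OC(=O)/C=C/c2ccc(O[Si](C(C)C)(C(C)C)C(C)C)cc2)[C@]2(C)[C@@H](CB3C4CCCC3CCC4)C(COB3C4CCCC3CCC4)=CC[C@@]12O | intermediate
28 | 5α,11,12-trihydroxydrim-7-en-1β-yl (E)-3-[4-(triisopropylsilyloxy)phenyl]prop-2-enoate | CC1(C)CC[C@@H](OC(=O)/C=C/c2ccc(O[Si](C(C)C)(C(C)C)C(C)C)cc2)[C@]2(C)[C@@H](CO)C(CO)=CC[C@@]12O | intermediate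
29 | 5α-hydroxy-11,12-dioxodrim-7-en-1β-yl (E)-3-[4-(triisopropylsilyloxy)phenyl]prop-2-enoate | CC1(C)CC[C@@H](OC(=O)/C=C/c2ccc(O[Si](C(C)C)(C(C)C)C(C)C)cc2)[C@]2(C)[C@@H](C=O)C(C=O)=CC[C@@]12O | intermediate
30 | CNP0323926.1, 5α-hydroxy-11,12-dioxodrim-7-en-1β-yl (E)-3-(4-hydroxyphenyl)prop-2-enoate | CC1(C)CC[C@@H](OC(=O)/C=C/c2ccc(O)cc2)[C@]2(C)[C@@H](C=O)C(C=O)=CC[C@@]12O | target

**Count**
Total steps: 19. Longest linear sequence: 18 (steps 1–10 and 12–19; step 11 is the side branch).

**Steps most likely to fail**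

Step 7 (key step). The enolate may be protonated by the alcoholic medium before it reaches the aldehyde, so that only the radical half of the cascade takes place. The fallback sets out from 9: the same iron hydride conditions are run to the open-chain Giese adduct benzyl 4-[(1R,2R,3R)-3-[(tert-butyldimethylsilyl)oxy]-2-formyl-1-hydroxy-2-methylcyclohexyl]-4-methylpentanoate F1, and ring A is then closed in a separate ionic step by deprotonation of the ester with LiHMDS (2.2 equiv, THF, −78 °C) and intramolecular aldol addition. This comes back to the route at 13.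

Step 16. The hindered, enolisable C9 ketone may resist methylenation, or the Lewis-acidic titanium reagent may ionise the allylic and tertiary alcohols. The fallback sets out from 25: Corey–Chaykovsky epoxidation (Me3SI, KHMDS, THF, −20 °C; axial attack anti to the C10 methyl) should give 9β,11-epoxy-5α,12-dihydroxydrim-7-en-1β-yl (E)-3-[4-(triisopropylsilyloxy)phenyl]prop-2-enoate F2. Meinwald rearrangement (MgBr2·OEt2, CH2Cl2, −40 °C), in which hydride shifts from C11 to the α face of C9, should give 5α,12-dihydroxy-11-oxodrim-7-en-1β-yl (E)-3-[4-(triisopropylsilyloxy)phenyl]prop-2-enoate F3 (possibly as its 11,12-lactol). NaBH4 in MeOH at −20 °C then comes back to the route at 28. This detour also removes the dependence on the facial selectivity of the hydroboration in step 17.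

Step 5. The bulky alkenyl nucleophile may attack the ketone with poor facial selectivity, or enolise it. The fallback sets out from 6: the small, linear ethynylmagnesium bromide (CeCl3, THF, −78 °C), which favours axial attack more strongly, should give (1R,2R,3R)-3-[(tert-butyldimethylsilyl)oxy]-1-ethynyl-2-methyl-2-[(triethylsilyloxy)methyl]cyclohexan-1-ol F4. Zirconium-catalysed methylalumination of the terminal alkyne (AlMe3, Cp2ZrCl2 cat., CH2Cl2; then water; Negishi carboalumination) turns the ethynyl group into the isopropenyl group and comes back to the route at 8.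

**Further compounds**
F1 | step 7 | benzyl 4-[(1R,2R,3R)-3-[(tert-butyldimethylsilyl)oxy]-2-formyl-1-hydroxy-2-methylcyclohexyl]-4-methylpentanoate | C[C@]1(C=O)[C@](O)(C(C)(C)CCC(=O)OCc2ccccc2)CCC[C@H]1O[Si](C)(C)C(C)(C)C
F2 | step 16 | 9β,11-epoxy-5α,12-dihydroxydrim-7-en-1β-yl (E)-3-[4-(triisopropylsilyloxy)phenyl]prop-2-enoate | CC1(C)CC[C@@H](OC(=O)/C=C/c2ccc(O[Si](C(C)C)(C(C)C)C(C)C)cc2)[C@]2(C)[C@]3(CO3)C(CO)=CC[C@@]12O
F3 | step 16 | 5α,12-dihydroxy-11-oxodrim-7-en-1β-yl (E)-3-[4-(triisopropylsilyloxy)phenyl]prop-2-enoate | CC1(C)CC[C@@H](OC(=O)/C=C/c2ccc(O[Si](C(C)C)(C(C)C)C(C)C)cc2)[C@]2(C)[C@@H](C=O)C(CO)=CC[C@@]12O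
F4 | step 5 | (1R,2R,3R)-3-[(tert-butyldimethylsilyl)oxy]-1-ethynyl-2-methyl-2-[(triethylsilyloxy)methyl]cyclohexan-1-ol | C[C@]1(CO[Si](CC)(CC)CC)[C@](O)(C#C)CCC[C@H]1O[Si](C)(C)C(C)(C)C
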